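**Retrosynthetic overview**

1. Numbering (ent-kaurane type): ring A = C1–C5, C10 (C18 methyl and C19 carboxyl on C4, C6 carboxyl on C5, C20 methyl on C10); ring C = C8, C9, C11 (ketone), C12, C13, C14; ring D = C8, C14, C13, C16 (=C17), C15; C7 is the formyl carbon on C8.
2. Target 22 ⇐ diallyl ester 21 (deallylation) ⇐ union of ring A with the carbocyclic core across the C9–C10 bond, ring D being closed in the same operation.
3. Enabling feature: C9 sits between the C11 ketone and the formyl-bearing C8. Cutting C8–C15 as well reveals the ene-1,4-dicarbonyl 19, whose C8=C9 bond is flanked by C7=O and C11=O and accepts a tertiary C10 radical at C9. The α-formyl C8 carbanion that results is 1,3 to C13, whose 2-(chloromethyl)vinyl arm (C15–C17) closes ring D by alkylation.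
4. Ring A radical precursor 10 (tertiary caesium oxalate) ⇐ keto lactone 4, whose temporary γ-lactone ring locks the cis C6/C19 relationship ⇐ enone ester 1 by asymmetric conjugate methylation and formaldehyde aldol.
5. Acceptor 19 ⇐ cyclohexenone ester 16 ⇐ hetero-Diels–Alder reaction and aldol condensation from dienyl keto ester 13. Ring order: A (present in 1) → C (step 8) → D (step 12).

Key step: step 12

Remark: the ligand antipodes in steps 1 and 7 are taken to be those that give the configurations drawn; if the sense of induction is the opposite, the enantiomeric ligand is used.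

**Route**

Step 1
Reactants: 1 methyl 3-oxocyclohex-1-ene-1-carboxylate
Product: 4 (3aS,7aR)-7a-methylhexahydro-2-benzofuran-1,4-dione, via methylzinc enolate 2 (not isolated), via hydroxymethyl keto ester 3 (not isolated)
Conditions: Me2Zn (3 equiv), Cu(OTf)2 (2.5 mol%), chiral sulfonate-bridged N-heterocyclic carbene ligand (imidazolinium salt, 5 mol%), t-BuOMe, −30 °C; then HCHO (gas), −78 → −20 °C; aq. NH4Cl; then p-TsOH·H2O (cat.), CH2Cl2, rt
Reagents that add atoms: dimethylzinc C[Zn]C; formaldehyde C=O
Why: Copper-catalysed enantioselective conjugate addition of Me2Zn to the β-carboxy enone should set the methyl/ester quaternary centre (C4) under ligand control, the zinc enolate 2 is trapped regiospecifically by formaldehyde in a tandem aldol reaction, and acid-promoted lactonisation onto the neighbouring ester, possible only for the cis isomer of the epimerisable α-keto centre (C5), should give the cis-fused keto lactone that fixes the future C6/C19 cis relationship.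

Step 2
Reactants: 4 (3aS,7aR)-7a-methylhexahydro-2-benzofuran-1,4-dione
Product: 5 (3aS,4S,7aR)-4-hydroxy-4,7a-dimethylhexahydro-2-benzofuran-1(3H)-one
Conditions: MeMgBr (1.5 equiv), CeCl3 (1.5 equiv), THF, −78 °C; aq. NH4Cl
Reagents that add atoms: methylmagnesium bromide C[Mg]Br
Why: Organocerium 1,2-addition should take the ketone in preference to the lactone carbonyl on a quaternary carbon without enolising or eliminating the β-acyloxy ketone; the new carbinol centre (drawn as the epimer from attack anti to the lactone ring) is of no consequence because it becomes the planar C10 radical in step 12.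

Step 3
Reactants: 5 (3aS,4S,7aR)-4-hydroxy-4,7a-dimethylhexahydro-2-benzofuran-1(3H)-one
Product: 8 diallyl (1R,2R,3S)-3-hydroxy-1,3-dimethylcyclohexane-1,2-dicarboxylate, via potassium hydroxy carboxylate 6 (not isolated), via hydroxy diacid 7 (not isolated)
Conditions: KOH, H2O–MeOH, 50 °C; then pH 6.7 phosphate buffer, TEMPO (cat.), NaOCl (cat.), NaClO2, MeCN, 35 °C; HCl to pH 3 (0 °C), EtOAc; then allyl bromide, Cs2CO3, DMF, rt
Reagents that add atoms: potassium hydroxide [K+].[OH-]; sodium chlorite [Na+].[O-]Cl=O; allyl bromide C=CCBr
Why: Saponification of the γ-lactone, TEMPO/chlorite oxidation of the freed primary alcohol to the acid at near-neutral pH (conditions that should not epimerise the α-centre C5, so the cis relationship set by the lactone is kept) and double O-alkylation of the dicarboxylate with allyl bromide should give the cis diallyl diester with the tertiary alcohol untouched.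

Step 4
Reactants: 8 diallyl (1R,2R,3S)-3-hydroxy-1,3-dimethylcyclohexane-1,2-dicarboxylate
Product: 9 diallyl (1R,2R,3S)-3-[(methoxyoxalyl)oxy]-1,3-dimethylcyclohexane-1,2-dicarboxylate
Conditions: ClC(O)CO2Me (1.5 equiv), Et3N, DMAP (cat.), CH2Cl2, 0 °C → rt
Reagents that add atoms: methyl chlorooxoacetate COC(=O)C(Cl)=O
Why: DMAP-catalysed acylation of the hindered tertiary alcohol with the very reactive oxalyl half-ester chloride is the standard entry to tertiary alkyl oxalates and creates no stereocentre.

Step 5
Reactants: 9 diallyl (1R,2R,3S)-3-[(methoxyoxalyl)oxy]-1,3-dimethylcyclohexane-1,2-dicarboxylate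
Product: 10 caesium 2-{[(1S,2R,3R)-2,3-bis(allyloxycarbonyl)-1,3-dimethylcyclohexyl]oxy}-2-oxoacetate
Conditions: CsOH·H2O (1.0 equiv), THF–H2O, rt
Reagents that add atoms: caesium hydroxide [Cs+].[OH-]
Why: The oxalate methyl ester is far more electrophilic than the two hindered allyl esters, so one equivalent of hydroxide should saponify it selectively to the photoactive caesium oxalate.

Step 6
Reactants: 11 methacrolein; 12 ethyl 2-oxo-3-(triphenyl-λ5-phosphanylidene)propanoate
Product: 13 ethyl (3E)-5-methyl-2-oxohexa-3,5-dienoate
Conditions: CH2Cl2, rt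
Reagents that add atoms: none
Why: Wittig olefination with a ketone-stabilised ylide should give the (E)-β,γ-unsaturated α-keto ester.

Step 7
Reactants: 13 ethyl (3E)-5-methyl-2-oxohexa-3,5-dienoate
Product: 15 ethyl (4R)-2,6-dioxo-4-(prop-1-en-2-yl)heptanoate, via methoxy dihydropyran 14 (not isolated)
Conditions: 2-methoxypropene (3 equiv), Cu(OTf)2 (10 mol%), (S,S)-t-Bu-box (11 mol%), THF, −78 → −40 °C; then 1 M HCl, THF, 0 °C
Reagents that add atoms: 2-methoxypropene COC(C)=C
Why: Inverse-electron-demand hetero-Diels–Alder reaction of the copper-chelated 1-oxadiene with the enol ether should set C13 under bis(oxazoline) ligand control, and acidic hydrolysis of the mixed ketal then gives the 1,5-diketone; the distal isopropenyl group is a spectator.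

Step 8
Reactants: 15 ethyl (4R)-2,6-dioxo-4-(prop-1-en-2-yl)heptanoate
Product: 16 ethyl (5S)-3-oxo-5-(prop-1-en-2-yl)cyclohex-1-ene-1-carboxylate
Conditions: p-TsOH·H2O (10 mol%), toluene, 80 °C
Reagents that add atoms: none
Why: Intramolecular aldol condensation of the methyl ketone (C9) onto the highly electrophilic α-keto ester carbonyl (C8) followed by dehydration should close ring C as the only six-membered option, and C13 is not enolisable and stays untouched.

Step 9
Reactants: 16 ethyl (5S)-3-oxo-5-(prop-1-en-2-yl)cyclohex-1-ene-1-carboxylate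
Product: 17 ethyl (5S)-5-(3-chloroprop-1-en-2-yl)-3-oxocyclohex-1-ene-1-carboxylate
Conditions: NCS (1.1 equiv), PhSeCl (10 mol%), CH2Cl2, rt
Reagents that add atoms: N-chlorosuccinimide O=C1CCC(=O)N1Cl
Why: Selenium-catalysed ene-type allylic chlorination should convert the electron-rich 1,1-disubstituted alkene into the transposed allylic chloride (the same 2-substituted allyl unit) while the electron-poor enone alkene stays inert.

Step 10
Reactants: 17 ethyl (5S)-5-(3-chloroprop-1-en-2-yl)-3-oxocyclohex-1-ene-1-carboxylate
Product: 18 (5S)-5-(3-chloroprop-1-en-2-yl)-3-(hydroxymethyl)cyclohex-2-en-1-ol (both C1 epimers)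
Conditions: i-Bu2AlH (4.5 equiv), CH2Cl2, −78 °C; Rochelle salt
Reagents that add atoms: none
Why: Hydride 1,2-reduction of both the unsaturated ester and the enone carbonyl at low temperature should leave the allylic chloride and the alkenes intact, and the new carbinol centre is irrelevant because it is re-oxidised in step 11.

Step 11
Reactants: 18 (5S)-5-(3-chloroprop-1-en-2-yl)-3-(hydroxymethyl)cyclohex-2-en-1-ol
Product: 19 (5S)-5-(3-chloroprop-1-en-2-yl)-3-oxocyclohex-1-ene-1-carbaldehyde
Conditions: MnO2 (excess), CH2Cl2, rt; used at once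
Reagents that add atoms: none
Why: Allylic oxidation with MnO2 should take both allylic alcohols to the ene-1,4-dicarbonyl acceptor without touching the allylic chloride.

Step 12
Reactants: 10 caesium 2-{[(1S,2R,3R)-2,3-bis(allyloxycarbonyl)-1,3-dimethylcyclohexyl]oxy}-2-oxoacetate; 19 (5S)-5-(3-chloroprop-1-en-2-yl)-3-oxocyclohex-1-ene-1-carbaldehyde
Product: 21 diallyl (1R,2S,3S)-3-[(1R,2S,5S)-1-formyl-6-methylidene-3-oxobicyclo[3.2.1]octan-2-yl]-1,3-dimethylcyclohexane-1,2-dicarboxylate, via caesium enolate 20 (not isolated)
Conditions: Ir[dF(CF3)ppy]2(dtbbpy)PF6 (2 mol%), t-BuOH (2 equiv), degassed DME–DMF (3:1), blue LEDs, 40 °C; then 60 °C in the dark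
Reagents that add atoms: none
Why: Proposed new method: the photo-excited trivalent iridium complex oxidises oxalate 10, which loses two CO2 to give the tertiary C10 radical; this adds to C9, the unsubstituted terminus of the C8=C9 bond of 19 that is activated from both sides (C7 formyl, C11 ketone), and the α-formyl C8 radical is reduced by the divalent iridium species to caesium enolate 20, so the sequence is redox-neutral and needs no external base. Enolate 20 then closes ring D by 5-exo-tet C-alkylation at the allylic chloride carbon C15, forming the C8 quaternary centre and the bicyclo[3.2.1]octane. The closest known reactions are radical conjugate additions of tertiary alkyl oxalates used for fragment coupling and carboxylate-derived radical addition–polar cyclisation cascades, here extended to an enal acceptor and to a five-membered ring closing on a quaternary carbon. C10 is set by approach of 19 to the planar radical on the face opposite the cis ester groups on C5 and C4, and C8 is fixed by the tether, because C15 can reach only the enolate face that carries the C13 arm. C9 is set because its epimers interconvert faster than they cyclise: allylic 1,3-strain with the exocyclic enolate and the incoming C15 force ring A axial and trans to the C13 arm in the cyclising conformer, the unreactive epimer is equilibrated through the ketone enolate of the protonated adduct by the tert-butanol/caesium tert-butoxide shuttle, and after closure H9 is equatorial and flanked by two quaternary carbons, which should protect it from base. The selectivities needed, attack at C9 rather than C8 and C- rather than O-alkylation, follow from the steric preference of a tertiary radical for the CH terminus and from a five-membered carbocyclic transition state against a seven-membered enol ether.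

Step 13
Reactants: 21 diallyl (1R,2S,3S)-3-[(1R,2S,5S)-1-formyl-6-methylidene-3-oxobicyclo[3.2.1]octan-2-yl]-1,3-dimethylcyclohexane-1,2-dicarboxylate
Product: 22 (1R,2S,3S)-3-[(1R,2S,5S)-1-formyl-6-methylidene-3-oxobicyclo[3.2.1]octan-2-yl]-1,3-dimethylcyclohexane-1,2-dicarboxylic acid
Conditions: Pd(PPh3)4 (5 mol%), TolSO2Na (2.5 equiv), THF–MeOH, rt; then 0.5 M HCl to pH 3
Reagents that add atoms: none
Why: Tsuji–Trost allyl transfer from both allyl esters to the sulfinate, catalysed by zerovalent palladium under neutral conditions, should free the diacid without enolising C9 or isomerising the exocyclic alkene.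

**Compound list**

1 | methyl 3-oxocyclohex-1-ene-1-carboxylate | COC(=O)C1=CC(=O)CCC1 | starting material
2 | methyl (1R)-1-methyl-3-[(methylzincio)oxy]cyclohex-2-ene-1-carboxylate | C[Zn]OC1=C[C@](C)(C(=O)OC)CCC1 | intermediate
3 | methyl (1R)-2-(hydroxymethyl)-1-methyl-3-oxocyclohexane-1-carboxylate (both C2 epimers) | O=C1CCC[C@@](C)(C(=O)OC)C1CO | intermediate
4 | (3aS,7aR)-7a-methylhexahydro-2-benzofuran-1,4-dione | O=C1CCC[C@@]2(C)C(=O)OC[C@@H]12 | intermediate
5 | (3aS,4S,7aR)-4-hydroxy-4,7a-dimethylhexahydro-2-benzofuran-1(3H)-one | C[C@]1(O)CCC[C@@]2(C)C(=O)OC[C@@H]12 | intermediate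
6 | potassium (1R,2S,3S)-3-hydroxy-2-(hydroxymethyl)-1,3-dimethylcyclohexane-1-carboxylate | O[C@@]1(C)CCC[C@@](C)(C(=O)[O-])[C@H]1CO.[K+] | intermediate
7 | (1R,2R,3S)-3-hydroxy-1,3-dimethylcyclohexane-1,2-dicarboxylic acid | O[C@@]1(C)CCC[C@@](C)(C(=O)O)[C@H]1C(=O)O | intermediate
8 | diallyl (1R,2R,3S)-3-hydroxy-1,3-dimethylcyclohexane-1,2-dicarboxylate | O[C@@]1(C)CCC[C@@](C)(C(=O)OCC=C)[C@H]1C(=O)OCC=C | intermediate
9 | diallyl (1R,2R,3S)-3-[(methoxyoxalyl)oxy]-1,3-dimethylcyclohexane-1,2-dicarboxylate | COC(=O)C(=O)O[C@@]1(C)CCC[C@@](C)(C(=O)OCC=C)[C@H]1C(=O)OCC=C | intermediate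
10 | caesium 2-{[(1S,2R,3R)-2,3-bis(allyloxycarbonyl)-1,3-dimethylcyclohexyl]oxy}-2-oxoacetate | [Cs+].[O-]C(=O)C(=O)O[C@@]1(C)CCC[C@@](C)(C(=O)OCC=C)[C@H]1C(=O)OCC=C | intermediate
11 | methacrolein (2-methylprop-2-enal) | CC(=C)C=O | starting material
12 | ethyl 2-oxo-3-(triphenyl-λ5-phosphanylidene)propanoate | CCOC(=O)C(=O)C=P(c1ccccc1)(c1ccccc1)c1ccccc1 | starting material
13 | ethyl (3E)-5-methyl-2-oxohexa-3,5-dienoate | CCOC(=O)C(=O)/C=C/C(C)=C | intermediate
14 | ethyl (4R)-2-methoxy-2-methyl-4-(prop-1-en-2-yl)-3,4-dihydro-2H-pyran-6-carboxylate (C2 epimers) | CCOC(=O)C1=C[C@H](C(C)=C)CC(C)(OC)O1 | intermediate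
15 | ethyl (4R)-2,6-dioxo-4-(prop-1-en-2-yl)heptanoate | CCOC(=O)C(=O)C[C@H](C(C)=C)CC(C)=O | intermediate
16 | ethyl (5S)-3-oxo-5-(prop-1-en-2-yl)cyclohex-1-ene-1-carboxylate | CCOC(=O)C1=CC(=O)C[C@@H](C(C)=C)C1 | intermediate
17 | ethyl (5S)-5-(3-chloroprop-1-en-2-yl)-3-oxocyclohex-1-ene-1-carboxylate | CCOC(=O)C1=CC(=O)C[C@@H](C(=C)CCl)C1 | intermediate
18 | (5S)-5-(3-chloroprop-1-en-2-yl)-3-(hydroxymethyl)cyclohex-2-en-1-ol (both C1 epimers) | OCC1=CC(O)C[C@@H](C(=C)CCl)C1 | intermediate
19 | (5S)-5-(3-chloroprop-1-en-2-yl)-3-oxocyclohex-1-ene-1-carbaldehyde | O=CC1=CC(=O)C[C@@H](C(=C)CCl)C1 | intermediate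
20 | caesium enolate (at the formyl group) of diallyl (1R,2S,3S)-3-[(4S)-4-(3-chloroprop-1-en-2-yl)-2-formyl-6-oxocyclohexyl]-1,3-dimethylcyclohexane-1,2-dicarboxylate (C9 epimers) | [Cs+].[O-]C=C1C[C@H](C(=C)CCl)CC(=O)C1[C@]2(C)CCC[C@@](C)(C(=O)OCC=C)[C@H]2C(=O)OCC=C | intermediate
21 | diallyl (1R,2S,3S)-3-[(1R,2S,5S)-1-formyl-6-methylidene-3-oxobicyclo[3.2.1]octan-2-yl]-1,3-dimethylcyclohexane-1,2-dicarboxylate | C=C1C[C@]2(C=O)C[C@H]1CC(=O)[C@H]2[C@]1(C)CCC[C@@](C)(C(=O)OCC=C)[C@H]1C(=O)OCC=C | intermediate
22 | (1R,2S,3S)-3-[(1R,2S,5S)-1-formyl-6-methylidene-3-oxobicyclo[3.2.1]octan-2-yl]-1,3-dimethylcyclohexane-1,2-dicarboxylic acid | C=C1C[C@]2(C=O)C[C@H]1CC(=O)[C@H]2[C@]1(C)CCC[C@@](C)(C(=O)O)[C@H]1C(=O)O | target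

**Step count and risks**

Total step count: 13. Longest linear sequence: 8 steps (steps 6–13).

Steps most likely to fail:

Step 12 (Proposed new method). The cascade may stall after the radical addition if protonation of the enolate outruns ring closure. Facial selectivity at C10 on the monocyclic diester radical may be only moderate, and C9 epimerisation may be too slow to funnel both epimers into the cyclising one. The fallback separates the two events with known chemistry. It sets out from 10 and 19: the radical conjugate addition is run under the established aqueous oxalate conditions (same photocatalyst, DME–DMF, water, blue LEDs), where the enolate is simply protonated, to isolate the adduct diallyl (1R,2S,3S)-3-[(4S)-4-(3-chloroprop-1-en-2-yl)-2-formyl-6-oxocyclohexyl]-1,3-dimethylcyclohexane-1,2-dicarboxylate F1 as a mixture at C8 and C9. Ring D is then closed by a classical equilibrating intramolecular enolate alkylation (t-BuOK, t-BuOH–THF, 0 °C), in which the aldehyde α-carbon is the most acidic site and the only one whose alkylation gives a five-membered ring. The fallback comes back to the route at 21.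

Step 1. The zinc aldolate may undergo β-elimination or retro-aldol, formaldehyde may oligomerise, and lactonisation may be incomplete. The fallback sets out from 1: the conjugate-addition enolate is trapped with TMSOTf as the isolable enol silane methyl (1R)-1-methyl-3-[(trimethylsilyl)oxy]cyclohex-2-ene-1-carboxylate F2, which is hydroxymethylated in a separate Lewis-acid-catalysed Mukaiyama aldol reaction with aqueous formaldehyde (Yb(OTf)3, THF–H2O) to give 3. Acid then lactonises 3, and the fallback comes back to the route at 4.

Step 7. The dienyl keto ester may polymerise under Lewis acid, the enol ether may add to the keto carbonyl instead of the oxadiene, or face selectivity may be poor. The fallback sets out from 13 and makes the same C12–C13 bond by enamine catalysis: Michael addition of acetone with a cinchona-derived primary amine–thiourea catalyst, a known reaction of β,γ-unsaturated α-keto esters. It comes back to the route at 15; no new compound is made (F0).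

Further compounds
F1 | step 12 | diallyl (1R,2S,3S)-3-[(4S)-4-(3-chloroprop-1-en-2-yl)-2-formyl-6-oxocyclohexyl]-1,3-dimethylcyclohexane-1,2-dicarboxylate (mixture at C8 and C9) | O=CC1C[C@H](C(=C)CCl)CC(=O)C1[C@]2(C)CCC[C@@](C)(C(=O)OCC=C)[C@H]2C(=O)OCC=C
F2 | step 1 | methyl (1R)-1-methyl-3-[(trimethylsilyl)oxy]cyclohex-2-ene-1-carboxylate | C[Si](C)(C)OC1=C[C@](C)(C(=O)OC)CCC1
F0 | step 7 | none | none
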